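## Retrosynthetic overview

1. Ester C–O bond: target ⇒ (R)-chromenylmethanol 14 + O-acetylferuloyl chloride 17 (from ferulic acid); the phenolic acetate is removed last.
2. C6 acetyl ⇐ aryl bromide (Br/Li exchange, Weinreb amide); C3=C4 ⇐ chroman-4-ol ⇐ chroman-4-one 7.
3. Key C–C bond (C2–C3): Kabbe crossed aldol condensation of o-hydroxyacetophenone 5 with silyloxyacetone 2, closed by oxa-Michael addition.
4. C2 stereocentre: formed racemic in the Kabbe step, then resolved by catalyst-controlled reduction at C4 into two separable epimers, of which only the (2R,4S)-alcohol is carried on; C4 is erased by dehydration.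
5. Rings: both benzene rings are bought; the pyran ring is the only ring formed (step 4).

Assumption: the (S,S)-TsDPEN–Ru catalyst reduces both enantiomers of 7 with the facial sense known for chroman-4-one itself (4S); the two epimers are then told apart by NOE.

## Route

Step 1
Reactants: 1 hydroxyacetone
Product: 2 1-[(tert-butyldiphenylsilyl)oxy]propan-2-one
Conditions: TBDPSCl, imidazole, CH2Cl2, 0 °C → rt
Reagents that add atoms: tert-butyl(chloro)diphenylsilane (TBDPSCl), CC(C)(C)[Si](Cl)(c1ccccc1)c1ccccc1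
Why: Imidazole-mediated silyl ether formation at the primary alcohol gives a protected hydroxyacetone that is stable to amines, hydride and organolithiums.

Step 2
Reactants: 3 2',4'-dihydroxyacetophenone
Product: 4 1-(5-bromo-2,4-dihydroxyphenyl)ethanone
Conditions: NBS (1.0 equiv), MeCN, 0 °C → rt; recrystallise
Reagents that add atoms: N-bromosuccinimide, BrN1C(=O)CCC1=O
Why: Electrophilic aromatic bromination goes to C5, para to the 2-OH and ortho to the 4-OH, the only activated position that is not flanked by two substituents.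

Step 3
Reactants: 4 1-(5-bromo-2,4-dihydroxyphenyl)ethanone
Product: 5 1-[5-bromo-2-hydroxy-4-(methoxymethoxy)phenyl]ethanone
Conditions: MOMCl (1.1 equiv), i-Pr2NEt, CH2Cl2, 0 °C → rt
Reagents that add atoms: chloromethyl methyl ether (MOMCl), COCCl
Why: O-alkylation (MOM ether formation) occurs only at the free 4-OH because the 2-OH is hydrogen-bonded to the acetyl group, and that 2-OH is kept free for ring closure.

Step 4
Reactants: 5 1-[5-bromo-2-hydroxy-4-(methoxymethoxy)phenyl]ethanone; 2 1-[(tert-butyldiphenylsilyl)oxy]propan-2-one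
Product: 7 rac-6-bromo-2-{[(tert-butyldiphenylsilyl)oxy]methyl}-7-(methoxymethoxy)-2-methyl-2,3-dihydro-4H-chromen-4-one, via enone 6 (not isolated)
Conditions: pyrrolidine (0.5–1 equiv), toluene, 4 Å MS, 80–110 °C
Reagents that add atoms: none
Why: In this Kabbe condensation the pyrrolidine-mediated crossed aldol condensation between the acetyl CH3 of 5 and the ketone carbonyl of 2 forms the C2–C3 bond, and the enone is closed by intramolecular oxa-Michael addition of the ortho phenol, which creates the quaternary C2 centre as a racemate.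

Step 5
Reactants: 7 rac-6-bromo-2-{[(tert-butyldiphenylsilyl)oxy]methyl}-7-(methoxymethoxy)-2-methyl-2,3-dihydro-4H-chromen-4-one
Product: 8 (2R,4S)-6-bromo-2-{[(tert-butyldiphenylsilyl)oxy]methyl}-7-(methoxymethoxy)-2-methyl-3,4-dihydro-2H-chromen-4-ol
Conditions: RuCl[(S,S)-TsDPEN](p-cymene) (2 mol%), HCO2H/Et3N (5:2), EtOAc, 40 °C; then silica chromatography
Reagents that add atoms: none
Why: Noyori asymmetric transfer hydrogenation is catalyst-controlled and makes C4 (S) in both enantiomers of 7, so the racemate becomes two diastereomeric alcohols that are separated on silica, and the one kept, with 4-OH trans to CH2OSi, carries (R) at C2.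

Step 6
Reactants: 8 (2R,4S)-6-bromo-2-{[(tert-butyldiphenylsilyl)oxy]methyl}-7-(methoxymethoxy)-2-methyl-3,4-dihydro-2H-chromen-4-ol
Product: 10 tert-butyl{[(2R)-6-bromo-7-(methoxymethoxy)-2-methyl-2H-chromen-2-yl]methoxy}diphenylsilane, via mesylate 9 (not isolated)
Conditions: MsCl, Et3N, CH2Cl2, 0 °C; then DBU, rt → 40 °C
Reagents that add atoms: none
Why: Mesylation of the electron-rich benzylic alcohol followed by base-induced elimination (dehydration) can only give the C3=C4 alkene because C2 is quaternary, and the non-acidic conditions erase C4 while leaving C2 and the MOM ether untouched.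

Step 7
Reactants: 10 tert-butyl{[(2R)-6-bromo-7-(methoxymethoxy)-2-methyl-2H-chromen-2-yl]methoxy}diphenylsilane
Product: 12 1-[(2R)-2-{[(tert-butyldiphenylsilyl)oxy]methyl}-7-(methoxymethoxy)-2-methyl-2H-chromen-6-yl]ethanone, via aryllithium 11 (not isolated)
Conditions: n-BuLi (1.1 equiv), THF, −78 °C; MeC(O)N(OMe)Me, −78 → 0 °C; aq. NH4Cl
Reagents that add atoms: N-methoxy-N-methylacetamide, CC(=O)N(C)OC
Why: Bromine–lithium exchange is faster at −78 °C than any reaction at the ethers or the alkene, and the ortho-MOM-stabilised aryllithium is acylated only once in this Weinreb ketone synthesis because the chelated tetrahedral adduct survives until work-up.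

Step 8
Reactants: 12 1-[(2R)-2-{[(tert-butyldiphenylsilyl)oxy]methyl}-7-(methoxymethoxy)-2-methyl-2H-chromen-6-yl]ethanone
Product: 13 1-[(2R)-2-{[(tert-butyldiphenylsilyl)oxy]methyl}-7-hydroxy-2-methyl-2H-chromen-6-yl]ethanone
Conditions: conc. HCl (cat.), MeOH/THF, rt, dark
Reagents that add atoms: none
Why: Acid-catalysed acetal cleavage removes the MOM group under very mild conditions because the phenol is ortho to the acetyl group, while the TBDPS ether and the chromene tolerate dilute acid at room temperature.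

Step 9
Reactants: 13 1-[(2R)-2-{[(tert-butyldiphenylsilyl)oxy]methyl}-7-hydroxy-2-methyl-2H-chromen-6-yl]ethanone
Product: 14 1-[(2R)-7-hydroxy-2-(hydroxymethyl)-2-methyl-2H-chromen-6-yl]ethanone
Conditions: TBAF/AcOH (1:1, 1.5 equiv), THF, 0 °C → rt, dark
Reagents that add atoms: none
Why: Fluoride-induced desilylation, driven by the strong Si–F bond, frees the primary alcohol, and the acetic acid buffer keeps the medium close to neutral.

Step 10
Reactants: 15 (E)-ferulic acid
Product: 16 (E)-3-(4-acetoxy-3-methoxyphenyl)prop-2-enoic acid (O-acetylferulic acid)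
Conditions: Ac2O, pyridine, rt; then H2O
Reagents that add atoms: acetic anhydride, CC(=O)OC(C)=O
Why: Acetylation of the phenol (nucleophilic acyl substitution) masks it so that the acid can be activated without self-esterification, and any mixed anhydride is hydrolysed in the aqueous work-up.

Step 11
Reactants: 16 (E)-3-(4-acetoxy-3-methoxyphenyl)prop-2-enoic acid
Product: 17 (E)-3-(4-acetoxy-3-methoxyphenyl)prop-2-enoyl chloride
Conditions: (COCl)2, DMF (cat.), CH2Cl2, 0 °C → rt; used crude
Reagents that add atoms: oxalyl chloride, ClC(=O)C(Cl)=O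
Why: Acid chloride formation through the Vilsmeier-type chloroiminium species runs at or below room temperature and leaves the aryl acetate and the E-alkene unchanged.

Step 12
Reactants: 14 1-[(2R)-7-hydroxy-2-(hydroxymethyl)-2-methyl-2H-chromen-6-yl]ethanone; 17 (E)-3-(4-acetoxy-3-methoxyphenyl)prop-2-enoyl chloride (1.3 equiv)
Product: 18 [(2R)-6-acetyl-7-hydroxy-2-methyl-2H-chromen-2-yl]methyl (E)-3-(4-acetoxy-3-methoxyphenyl)prop-2-enoate
Conditions: pyridine, DMAP (5 mol%), CH2Cl2, 0 °C → rt, dark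
Reagents that add atoms: none
Why: This acylation (nucleophilic acyl substitution) takes place at the primary alcohol because the 7-OH is hydrogen-bonded to the acetyl group and far less nucleophilic, and any aryl ester formed there is cleaved again in step 13.

Step 13
Reactants: 18 [(2R)-6-acetyl-7-hydroxy-2-methyl-2H-chromen-2-yl]methyl (E)-3-(4-acetoxy-3-methoxyphenyl)prop-2-enoate
Product: 19 [(2R)-6-acetyl-7-hydroxy-2-methyl-2H-chromen-2-yl]methyl (E)-3-(4-hydroxy-3-methoxyphenyl)prop-2-enoate (target)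
Conditions: pyrrolidine (5 equiv), CH2Cl2, rt, 30 min, dark; dilute HCl wash
Reagents that add atoms: none
Why: Aminolysis of aryl esters by pyrrolidine is far faster than that of the alkyl cinnamate, so the phenolic acetate is removed selectively without touching the ester link, the ketone or the C2 stereocentre.

## Compound list

1 | hydroxyacetone (1-hydroxypropan-2-one) | CC(=O)CO | starting material
2 | 1-[(tert-butyldiphenylsilyl)oxy]propan-2-one | CC(=O)CO[Si](c1ccccc1)(c1ccccc1)C(C)(C)C | intermediate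
3 | 2',4'-dihydroxyacetophenone | CC(=O)c1ccc(O)cc1O | starting material
4 | 1-(5-bromo-2,4-dihydroxyphenyl)ethanone | CC(=O)c1cc(Br)c(O)cc1O | intermediate
5 | 1-[5-bromo-2-hydroxy-4-(methoxymethoxy)phenyl]ethanone | CC(=O)c1cc(Br)c(OCOC)cc1O | intermediate
6 | enone: 1-[5-bromo-2-hydroxy-4-(methoxymethoxy)phenyl]-4-[(tert-butyldiphenylsilyl)oxy]-3-methylbut-2-en-1-one (E/Z) | CC(CO[Si](c1ccccc1)(c1ccccc1)C(C)(C)C)=CC(=O)c1cc(Br)c(OCOC)cc1O | intermediate (not isolated)
7 | rac-6-bromo-2-{[(tert-butyldiphenylsilyl)oxy]methyl}-7-(methoxymethoxy)-2-methyl-2,3-dihydro-4H-chromen-4-one | CC1(CO[Si](c2ccccc2)(c2ccccc2)C(C)(C)C)CC(=O)c2cc(Br)c(OCOC)cc2O1 | intermediate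
8 | (2R,4S)-6-bromo-2-{[(tert-butyldiphenylsilyl)oxy]methyl}-7-(methoxymethoxy)-2-methyl-3,4-dihydro-2H-chromen-4-ol (4-OH trans to CH2OSi) | CC(C)(C)[Si](c1ccccc1)(c1ccccc1)OC[C@@]1(C)C[C@H](O)c2cc(Br)c(OCOC)cc2O1 | intermediate
9 | mesylate: (2R,4S)-6-bromo-2-{[(tert-butyldiphenylsilyl)oxy]methyl}-7-(methoxymethoxy)-2-methyl-3,4-dihydro-2H-chromen-4-yl methanesulfonate | CC(C)(C)[Si](c1ccccc1)(c1ccccc1)OC[C@@]1(C)C[C@H](OS(C)(=O)=O)c2cc(Br)c(OCOC)cc2O1 | intermediate (not isolated)
10 | tert-butyl{[(2R)-6-bromo-7-(methoxymethoxy)-2-methyl-2H-chromen-2-yl]methoxy}diphenylsilane | CC(C)(C)[Si](c1ccccc1)(c1ccccc1)OC[C@@]1(C)C=Cc2cc(Br)c(OCOC)cc2O1 | intermediate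
11 | aryllithium: tert-butyl{[(2R)-6-lithio-7-(methoxymethoxy)-2-methyl-2H-chromen-2-yl]methoxy}diphenylsilane | CC(C)(C)[Si](c1ccccc1)(c1ccccc1)OC[C@@]1(C)C=Cc2cc([Li])c(OCOC)cc2O1 | intermediate (not isolated)
12 | 1-[(2R)-2-{[(tert-butyldiphenylsilyl)oxy]methyl}-7-(methoxymethoxy)-2-methyl-2H-chromen-6-yl]ethanone | CC(C)(C)[Si](c1ccccc1)(c1ccccc1)OC[C@@]1(C)C=Cc2cc(C(C)=O)c(OCOC)cc2O1 | intermediate
13 | 1-[(2R)-2-{[(tert-butyldiphenylsilyl)oxy]methyl}-7-hydroxy-2-methyl-2H-chromen-6-yl]ethanone | CC(C)(C)[Si](c1ccccc1)(c1ccccc1)OC[C@@]1(C)C=Cc2cc(C(C)=O)c(O)cc2O1 | intermediate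
14 | 1-[(2R)-7-hydroxy-2-(hydroxymethyl)-2-methyl-2H-chromen-6-yl]ethanone | OC[C@@]1(C)C=Cc2cc(C(C)=O)c(O)cc2O1 | intermediate
15 | (E)-ferulic acid | COc1cc(/C=C/C(=O)O)ccc1O | starting material
16 | (E)-3-(4-acetoxy-3-methoxyphenyl)prop-2-enoic acid | COc1cc(/C=C/C(=O)O)ccc1OC(C)=O | intermediate
17 | (E)-3-(4-acetoxy-3-methoxyphenyl)prop-2-enoyl chloride | COc1cc(/C=C/C(Cl)=O)ccc1OC(C)=O | intermediate
18 | [(2R)-6-acetyl-7-hydroxy-2-methyl-2H-chromen-2-yl]methyl (E)-3-(4-acetoxy-3-methoxyphenyl)prop-2-enoate | COc1cc(/C=C/C(=O)OC[C@@]2(C)C=Cc3cc(C(C)=O)c(O)cc3O2)ccc1OC(C)=O | intermediate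
19 | [(2R)-6-acetyl-7-hydroxy-2-methyl-2H-chromen-2-yl]methyl (E)-3-(4-hydroxy-3-methoxyphenyl)prop-2-enoate | COc1cc(/C=C/C(=O)OC[C@@]2(C)C=Cc3cc(C(C)=O)c(O)cc3O2)ccc1O | target

## Summary

Total step count: 13.
Longest linear sequence: 10 steps (steps 2, 3, 4, 5, 6, 7, 8, 9, 12, 13, from 3 to 19).

Steps most likely to fail:

**Step 4 (Kabbe condensation).** The α-silyloxy ketone 2 may self-condense or react sluggishly. The fallback sets out from 5 and 2. Compound 5 is doubly deprotonated with LiHMDS (2.2 equiv, THF, −78 °C) to the dilithium phenoxide–enolate of 5 F1. F1 adds to 2 in a directed crossed aldol addition and gives, after NH4Cl quench, racemic 1-[5-bromo-2-hydroxy-4-(methoxymethoxy)phenyl]-4-[(tert-butyldiphenylsilyl)oxy]-3-hydroxy-3-methylbutan-1-one F2. Catalytic PPTS in toluene at 80 °C dehydrates F2 to enone 6, which closes by oxa-Michael addition. The route is rejoined at 7.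

**Step 5 (reduction and epimer separation).** Alcohol 8 and its C2 epimer may not separate on silica. The fallback sets out from 7. Racemic 7 is resolved by preparative chiral SFC (polysaccharide carbamate phase, CO2/i-PrOH) into (2R)-6-bromo-2-{[(tert-butyldiphenylsilyl)oxy]methyl}-7-(methoxymethoxy)-2-methyl-2,3-dihydro-4H-chromen-4-one F3 and its (2S)-enantiomer F4, which is set aside. Each enantiomer now gives a single alcohol under the step 5 conditions. The enantiomer that gives the trans alcohol is F3, and its reduction delivers 8 with no diastereomer separation. The route is rejoined at 8.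

**Step 7 (lithiation and acylation).** The aryllithium 11 may be protonated by the enolisable amide, giving the debrominated chromene. The fallback sets out from 10. Stille coupling with tributyl(1-ethoxyvinyl)stannane (Pd(PPh3)4, toluene, 80 °C, dark) gives tert-butyl{[(2R)-6-(1-ethoxyethenyl)-7-(methoxymethoxy)-2-methyl-2H-chromen-2-yl]methoxy}diphenylsilane F5. Treatment with 2 M aqueous HCl in THF at room temperature to 40 °C hydrolyses the enol ether to the methyl ketone 12 and cleaves the MOM ether in the same pot. The route is rejoined at 13.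

## Further compounds

F1 | step 4 | dilithium phenoxide–enolate of 5 | [Li]OC(=C)c1cc(Br)c(OCOC)cc1O[Li]
F2 | step 4 | rac-1-[5-bromo-2-hydroxy-4-(methoxymethoxy)phenyl]-4-[(tert-butyldiphenylsilyl)oxy]-3-hydroxy-3-methylbutan-1-one | CC(O)(CO[Si](c1ccccc1)(c1ccccc1)C(C)(C)C)CC(=O)c1cc(Br)c(OCOC)cc1O
F3 | step 5 | (2R)-6-bromo-2-{[(tert-butyldiphenylsilyl)oxy]methyl}-7-(methoxymethoxy)-2-methyl-2,3-dihydro-4H-chromen-4-one | CC(C)(C)[Si](c1ccccc1)(c1ccccc1)OC[C@@]1(C)CC(=O)c2cc(Br)c(OCOC)cc2O1
F4 | step 5 | (2S)-6-bromo-2-{[(tert-butyldiphenylsilyl)oxy]methyl}-7-(methoxymethoxy)-2-methyl-2,3-dihydro-4H-chromen-4-one | CC(C)(C)[Si](c1ccccc1)(c1ccccc1)OC[C@]1(C)CC(=O)c2cc(Br)c(OCOC)cc2O1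
F5 | step 7 | tert-butyl{[(2R)-6-(1-ethoxyethenyl)-7-(methoxymethoxy)-2-methyl-2H-chromen-2-yl]methoxy}diphenylsilane | CC(C)(C)[Si](c1ccccc1)(c1ccccc1)OC[C@@]1(C)C=Cc2cc(C(=C)OCC)c(OCOC)cc2O1
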